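## Retrosynthetic overview

- **Numbering:** cyclohexene ring C1 (CH bearing the side chain), C2 (=CH), C3 (=C–CH3), C4, C5, C6 (CH–isopropenyl). Cq is the exocyclic quaternary carbon on C1.
- **Enabling feature:** the array C3=C2–C1–Cq (ring alkene, allylic ring methine, exocyclic fully substituted carbon) is a homoallyl unit, the opened form of a cyclopropylcarbinyl system. Trading Cq–CH3 for a temporary C2–Cq bond, and C3–CH3 for C3=O, leads back to a 7,7-dialkylbicyclo[4.1.0]heptan-2-one.
- **Key disconnection:** both cyclopropane bonds at C2 are cut (C1–C2, which closes the six-membered ring, and the temporary C2–Cq). This gives an acyclic α-diazoketone with an E-trisubstituted alkene C1=Cq. Alkene geometry sets Cq, and A(1,3) strain at C6 sets C1 and C2.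
- **Ring order:** the six- and three-membered rings form together in step 9. The three-membered ring is opened again in step 11 by invertive methylation at Cq, which also creates C2=C3. CO2Me at C6 masks the isopropenyl group against carbene and cation chemistry.
- **Precursor assembly:** the diazoketone comes from a one-flask union of three pieces. These are a citronellene-derived Grignard reagent, a geranyl-derived 1-alkyne (syn-carbocupration sets C1=Cq) and an L-glutamic-acid-derived α-triflyloxy diester (SN2 inversion sets C6).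

Key step: step 9

Assumption: the carbinol configuration of 21 is drawn for Grignard attack anti to the 7-endo chain; it is erased in step 11, so either epimer serves.

## Route

Step 1
Reactants: 1 (S)-β-citronellene [(3S)-3,7-dimethylocta-1,6-diene]
Product: 3 (4S)-4-methylhex-5-en-1-ol, via aldehyde 2 (not isolated)
Conditions: O3, CH2Cl2/MeOH, pyridine (cat.), Sudan III end-point, −78 °C; then NaBH4, −78 → 0 °C
Reagents that add atoms: ozone, [O-][O+]=O
Why: Chemoselective ozonolysis with reductive work-up should work because ozone attacks the electron-rich trisubstituted alkene much faster than the monosubstituted vinyl group, and the existing stereocentre is not touched.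

Step 2
Reactants: 3 (4S)-4-methylhex-5-en-1-ol
Product: 4 (3S)-6-bromo-3-methylhex-1-ene
Conditions: CBr4, PPh3, CH2Cl2, 0 °C
Reagents that add atoms: carbon tetrabromide, BrC(Br)(Br)Br
Why: The Appel reaction converts the primary alcohol into the bromide under neutral conditions that leave the vinyl group and the remote stereocentre alone.

Step 3
Reactants: 5 propargyl bromide (3-bromoprop-1-yne); 6 geranyl bromide [(2E)-1-bromo-3,7-dimethylocta-2,6-diene]
Product: 8 (5E)-6,10-dimethylundeca-5,9-dien-1-yne, via 1,3-dilithiopropyne 7 (not isolated)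
Conditions: n-BuLi (2 equiv), TMEDA, Et2O/hexane, −78 °C; then 6, −78 °C → rt; H2O
Reagents that add atoms: none
Why: In this propargylation with a propyne dianion the more basic sp3 carbon alkylates the allylic bromide by SN2 with retention of the E alkene, and the aqueous quench liberates the terminal alkyne.

Step 4
Reactants: 9 (2S)-5-oxotetrahydrofuran-2-carboxylic acid
Product: 10 dimethyl (2S)-2-hydroxypentanedioate
Conditions: MeOH, H2SO4 (cat.), reflux
Reagents that add atoms: methanol, CO
Why: Fischer esterification combined with acid-catalysed lactone methanolysis takes place only at the two acyl carbons, so the carbinol stereocentre is retained.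

Step 5
Reactants: 10 dimethyl (2S)-2-hydroxypentanedioate
Product: 11 dimethyl (2S)-2-[(trifluoromethanesulfonyl)oxy]pentanedioate
Conditions: Tf2O, 2,6-lutidine, CH2Cl2, −78 °C; used at once
Reagents that add atoms: triflic anhydride, O=S(=O)(OS(=O)(=O)C(F)(F)F)C(F)(F)F
Why: O-sulfonylation breaks no bond at carbon (retention) and turns the α-hydroxy ester into a strongly activated secondary SN2 electrophile.

Step 6
Reactants: 4 (3S)-6-bromo-3-methylhex-1-ene; 8 (5E)-6,10-dimethylundeca-5,9-dien-1-yne; 11 dimethyl (2S)-2-[(trifluoromethanesulfonyl)oxy]pentanedioate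
Product: 15 dimethyl (2S)-2-{(1E,5E)-6,10-dimethyl-2-[(4S)-4-methylhex-5-en-1-yl]undeca-1,5,9-trien-1-yl}pentanedioate, via Grignard reagent 12 (not isolated), via alkylcopper 13 (not isolated), via alkenylcopper 14 (not isolated)
Conditions: 4, Mg, Et2O; CuBr·SMe2, Et2O/Me2S, −45 °C; 8, −25 °C; then 11, P(OEt)3, DMPU, −78 → −20 °C
Reagents that add atoms: none
Why: Proposed new method: the alkylcopper·MgBr2 complex adds syn and with branched regiochemistry to the terminal alkyne (carbocupration), which places the methylhexenyl chain cis to copper and fixes the E alkene C1=Cq, and the configurationally stable alkenylcopper then displaces the ester-activated secondary triflate from the rear, so that C6 is set (S) by inversion; carbocupration followed by alkylation of alkenylcoppers, and the enantiospecific SN2 substitution of α-hydroxy-ester triflates by alkylcuprates or zinc-catalysed alkyl Grignard reagents, are the closest known reaction types, while the use of an alkenylcopper as the nucleophile is new.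

Step 7
Reactants: 15 dimethyl (2S)-2-{(1E,5E)-6,10-dimethyl-2-[(4S)-4-methylhex-5-en-1-yl]undeca-1,5,9-trien-1-yl}pentanedioate
Product: 16 (4S,5E,9E)-4-(methoxycarbonyl)-10,14-dimethyl-6-[(4S)-4-methylhex-5-en-1-yl]pentadeca-5,9,13-trienoic acid
Conditions: LiOH (1 equiv), THF/H2O, 0 °C; then 1 M HCl
Reagents that add atoms: lithium hydroxide, [Li+].[OH-]
Why: Regioselective saponification should take the unbranched ester, because the other one is α-branched and shielded by the alkenyl group, and one equivalent of base at 0 °C should leave C6 unepimerised.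

Step 8
Reactants: 16 (4S,5E,9E)-4-(methoxycarbonyl)-10,14-dimethyl-6-[(4S)-4-methylhex-5-en-1-yl]pentadeca-5,9,13-trienoic acid
Product: 18 methyl (2S,3E,7E)-2-(4-diazo-3-oxobutyl)-8,12-dimethyl-4-[(4S)-4-methylhex-5-en-1-yl]trideca-3,7,11-trienoate, via mixed anhydride 17 (not isolated)
Conditions: i-BuOCOCl, N-methylmorpholine, THF, −20 °C; then CH2N2, Et2O, 0 °C
Reagents that add atoms: diazomethane, C=[N+]=[N-]
Why: C-acylation of diazomethane by a mixed carbonic anhydride (first stage of the Arndt–Eistert sequence) is mild enough for the polyene, the methyl ester and the C6 stereocentre.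

Step 9
Reactants: 18 methyl (2S,3E,7E)-2-(4-diazo-3-oxobutyl)-8,12-dimethyl-4-[(4S)-4-methylhex-5-en-1-yl]trideca-3,7,11-trienoate
Product: 20 methyl (1S,2S,6S,7S)-7-[(3E)-4,8-dimethylnona-3,7-dien-1-yl]-7-[(4S)-4-methylhex-5-en-1-yl]-5-oxobicyclo[4.1.0]heptane-2-carboxylate, via copper carbene 19 (not isolated)
Conditions: bis(N-tert-butylsalicylaldiminato)copper(II) (5 mol %), toluene, reflux, slow addition of 18, high dilution
Reagents that add atoms: none
Why: The copper(II) precatalyst is reduced by 18 to copper(I), which expels N2 and gives the electrophilic α-oxo carbene 19 at C2; this adds suprafacially and asynchronously across C1=Cq, the C1–C2 bond leading while positive charge builds up on the dialkylated Cq. The closest known reaction type is the intramolecular diazoketone–alkene cyclopropanation of 1-diazoalk-6-en-2-ones, the standard entry to bicyclo[4.1.0]heptan-2-ones. The six-membered ring closes in a 6-exo-trig sense (C2 onto C1, Cq outside the ring) and the three-membered ring by collapse of C2 onto Cq, so that only the cis-fused bicycle can form. C1 and C2 are controlled by C6: A(1,3) strain with the methylhexenyl chain, which lies cis to C6 on the alkene, holds C6–H in the alkene plane, so the C5–C4–C3 tether can deliver C2 to one face only, the one that leaves CO2Me anti to the cyclopropane (C1/C6 trans). Cq is controlled by the alkene geometry, since syn addition copies the E alkene of 18 into the 7-endo methylhexenyl/7-exo homogeranyl arrangement. The step needs cyclopropanation of C1=Cq in preference to 1,5-C–H insertion at C6–H, to attack on the other three C=C bonds and to carbene dimerisation: the ester deactivates C6–H and stands in for the isopropenyl group that would otherwise compete at the same distance, the remaining alkenes could only react through rings of ten or more members, and slow addition at high dilution keeps 18 scarce.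

Step 10
Reactants: 20 methyl (1S,2S,6S,7S)-7-[(3E)-4,8-dimethylnona-3,7-dien-1-yl]-7-[(4S)-4-methylhex-5-en-1-yl]-5-oxobicyclo[4.1.0]heptane-2-carboxylate
Product: 21 methyl (1S,2S,5S,6S,7S)-7-[(3E)-4,8-dimethylnona-3,7-dien-1-yl]-5-hydroxy-5-methyl-7-[(4S)-4-methylhex-5-en-1-yl]bicyclo[4.1.0]heptane-2-carboxylate
Conditions: MeMgBr, LaCl3·2LiCl (cat.), THF, −78 °C; pH 7 buffer
Reagents that add atoms: methylmagnesium bromide, C[Mg]Br
Why: Grignard 1,2-addition should pick the ketone over the hindered α-branched ester at −78 °C, with attack anti to the 7-endo chain setting a carbinol centre that is erased in the next step.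

Step 11
Reactants: 21 methyl (1S,2S,5S,6S,7S)-7-[(3E)-4,8-dimethylnona-3,7-dien-1-yl]-5-hydroxy-5-methyl-7-[(4S)-4-methylhex-5-en-1-yl]bicyclo[4.1.0]heptane-2-carboxylate
Product: 24 methyl (1S,2S)-4-methyl-2-[(3S,7S,10E)-3,7,11,15-tetramethylhexadeca-1,10,14-trien-7-yl]cyclohex-3-ene-1-carboxylate, via aluminium alkoxide 22 (not isolated), via cyclopropylcarbinyl cation 23 (not isolated)
Conditions: AlMe3 (5 equiv), CH2Cl2/hexane, −78 → 0 °C; H2O work-up
Reagents that add atoms: trimethylaluminium, C[Al](C)C
Why: Proposed new method: AlMe3 first metalates the carbinol (22), further AlMe3 ionises the C3–O bond, which is both tertiary and cyclopropylcarbinylic, and in the bicyclo[4.1.0]hept-2-yl cation 23 only the exocyclic C2–Cq bond is aligned with the empty orbital at C3, so charge is relayed to the dialkylated Cq, where an aluminate methyl attacks anti to the breaking C2–Cq bond (inversion), releasing the ring strain, creating the C2=C3 alkene and setting the all-carbon quaternary centre as (S), while the AlMe3-complexed ester on the opposite ring face cannot reach the rear side of Cq; the closest known reaction types are the stereoinvertive substitution at quaternary cyclopropane carbons of cyclopropylcarbinyl derivatives through bicyclobutonium-type ions, the Julia cyclopropylcarbinyl-to-homoallyl rearrangement and the C-methylation of tertiary alcohols and chlorides by AlMe3.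

Step 12
Reactants: 24 methyl (1S,2S)-4-methyl-2-[(3S,7S,10E)-3,7,11,15-tetramethylhexadeca-1,10,14-trien-7-yl]cyclohex-3-ene-1-carboxylate
Product: 26 2-{(1S,2S)-4-methyl-2-[(3S,7S,10E)-3,7,11,15-tetramethylhexadeca-1,10,14-trien-7-yl]cyclohex-3-en-1-yl}propan-2-ol, via methyl ketone 25 (not isolated)
Conditions: MeLi (excess), Et2O, −78 → 0 °C; H2O
Reagents that add atoms: methyllithium, [Li]C
Why: Double addition of an organolithium to the ester gives the tertiary alcohol, the unactivated alkenes are inert, and any enolisation of 25 can only return the more stable trans arrangement at C6.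

Step 13
Reactants: 26 2-{(1S,2S)-4-methyl-2-[(3S,7S,10E)-3,7,11,15-tetramethylhexadeca-1,10,14-trien-7-yl]cyclohex-3-en-1-yl}propan-2-ol
Product: 28 (3S,4S)-1-methyl-4-(prop-1-en-2-yl)-3-[(3S,7S,10E)-3,7,11,15-tetramethylhexadeca-1,10,14-trien-7-yl]cyclohex-1-ene (CNP0208273.1), via sulfamate ester 27 (not isolated)
Conditions: Burgess reagent, toluene, 60 °C
Reagents that add atoms: none
Why: The Burgess dehydration (neutral syn elimination) should take one of the six accessible methyl hydrogens rather than the single hindered C6–H, because the isopropylidene isomer would suffer A(1,3) strain with the bulky C1 substituent, and no stereocentre is touched.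

## Compound list

1 | (S)-β-citronellene, (3S)-3,7-dimethylocta-1,6-diene | C=C[C@@H](C)CCC=C(C)C | starting material
2 | (4S)-4-methylhex-5-enal | C=C[C@@H](C)CCC=O | intermediate
3 | (4S)-4-methylhex-5-en-1-ol | C=C[C@@H](C)CCCO | intermediate
4 | (3S)-6-bromo-3-methylhex-1-ene | C=C[C@@H](C)CCCBr | intermediate
5 | propargyl bromide | C#CCBr | starting material
6 | geranyl bromide | CC(C)=CCC/C(C)=C/CBr | starting material
7 | 1,3-dilithiopropyne | [Li]CC#C[Li] | intermediate
8 | (5E)-6,10-dimethylundeca-5,9-dien-1-yne | C#CCC/C=C(\C)CCC=C(C)C | intermediate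
9 | (2S)-5-oxotetrahydrofuran-2-carboxylic acid | O=C1CC[C@@H](C(=O)O)O1 | starting material
10 | dimethyl (2S)-2-hydroxypentanedioate | COC(=O)CC[C@H](O)C(=O)OC | intermediate
11 | dimethyl (2S)-2-[(trifluoromethanesulfonyl)oxy]pentanedioate | COC(=O)CC[C@H](OS(=O)(=O)C(F)(F)F)C(=O)OC | intermediate
12 | (4S)-4-methylhex-5-en-1-ylmagnesium bromide | C=C[C@@H](C)CCC[Mg]Br | intermediate
13 | (4S)-4-methylhex-5-en-1-ylcopper(I) | C=C[C@@H](C)CCC[Cu] | intermediate
14 | (1E,5E)-6,10-dimethyl-2-[(4S)-4-methylhex-5-en-1-yl]undeca-1,5,9-trien-1-ylcopper(I) | [Cu]/C=C(\CCC[C@H](C)C=C)CC/C=C(\C)CCC=C(C)C | intermediate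
15 | dimethyl (2S)-2-{(1E,5E)-6,10-dimethyl-2-[(4S)-4-methylhex-5-en-1-yl]undeca-1,5,9-trien-1-yl}pentanedioate | COC(=O)CC[C@H](C(=O)OC)/C=C(\CCC[C@H](C)C=C)CC/C=C(\C)CCC=C(C)C | intermediate
16 | (4S,5E,9E)-4-(methoxycarbonyl)-10,14-dimethyl-6-[(4S)-4-methylhex-5-en-1-yl]pentadeca-5,9,13-trienoic acid | OC(=O)CC[C@H](C(=O)OC)/C=C(\CCC[C@H](C)C=C)CC/C=C(\C)CCC=C(C)C | intermediate
17 | isobutyl carbonic mixed anhydride of 16 | CC(C)COC(=O)OC(=O)CC[C@H](C(=O)OC)/C=C(\CCC[C@H](C)C=C)CC/C=C(\C)CCC=C(C)C | intermediate
18 | methyl (2S,3E,7E)-2-(4-diazo-3-oxobutyl)-8,12-dimethyl-4-[(4S)-4-methylhex-5-en-1-yl]trideca-3,7,11-trienoate | [N-]=[N+]=CC(=O)CC[C@H](C(=O)OC)/C=C(\CCC[C@H](C)C=C)CC/C=C(\C)CCC=C(C)C | intermediate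
19 | α-oxo copper carbene from 18 (ligands omitted) | [Cu]=CC(=O)CC[C@H](C(=O)OC)/C=C(\CCC[C@H](C)C=C)CC/C=C(\C)CCC=C(C)C | intermediate
20 | methyl (1S,2S,6S,7S)-7-[(3E)-4,8-dimethylnona-3,7-dien-1-yl]-7-[(4S)-4-methylhex-5-en-1-yl]-5-oxobicyclo[4.1.0]heptane-2-carboxylate (CO2Me anti to the cyclopropane, methylhexenyl 7-endo) | O=C1CC[C@H](C(=O)OC)[C@@H]2[C@H]1[C@@]2(CCC[C@H](C)C=C)CC/C=C(\C)CCC=C(C)C | intermediate
21 | methyl (1S,2S,5S,6S,7S)-7-[(3E)-4,8-dimethylnona-3,7-dien-1-yl]-5-hydroxy-5-methyl-7-[(4S)-4-methylhex-5-en-1-yl]bicyclo[4.1.0]heptane-2-carboxylate | C[C@]1(O)CC[C@H](C(=O)OC)[C@@H]2[C@H]1[C@@]2(CCC[C@H](C)C=C)CC/C=C(\C)CCC=C(C)C | intermediate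
22 | dimethylaluminium alkoxide of 21 | C[Al](C)O[C@@]1(C)CC[C@H](C(=O)OC)[C@@H]2[C@H]1[C@@]2(CCC[C@H](C)C=C)CC/C=C(\C)CCC=C(C)C | intermediate
23 | 2-methylbicyclo[4.1.0]hept-2-yl (cyclopropylcarbinyl) cation from 22 | C[C+]1CC[C@H](C(=O)OC)[C@@H]2[C@H]1[C@@]2(CCC[C@H](C)C=C)CC/C=C(\C)CCC=C(C)C | intermediate
24 | methyl (1S,2S)-4-methyl-2-[(3S,7S,10E)-3,7,11,15-tetramethylhexadeca-1,10,14-trien-7-yl]cyclohex-3-ene-1-carboxylate | C=C[C@@H](C)CCC[C@@](C)(CC/C=C(\C)CCC=C(C)C)[C@H]1C=C(C)CC[C@@H]1C(=O)OC | intermediate
25 | 1-{(1S,2S)-4-methyl-2-[(3S,7S,10E)-3,7,11,15-tetramethylhexadeca-1,10,14-trien-7-yl]cyclohex-3-en-1-yl}ethan-1-one | C=C[C@@H](C)CCC[C@@](C)(CC/C=C(\C)CCC=C(C)C)[C@H]1C=C(C)CC[C@@H]1C(C)=O | intermediate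
26 | 2-{(1S,2S)-4-methyl-2-[(3S,7S,10E)-3,7,11,15-tetramethylhexadeca-1,10,14-trien-7-yl]cyclohex-3-en-1-yl}propan-2-ol | C=C[C@@H](C)CCC[C@@](C)(CC/C=C(\C)CCC=C(C)C)[C@H]1C=C(C)CC[C@@H]1C(C)(C)O | intermediate
27 | triethylammonium N-(methoxycarbonyl)sulfamate ester of 26 | C=C[C@@H](C)CCC[C@@](C)(CC/C=C(\C)CCC=C(C)C)[C@H]1C=C(C)CC[C@@H]1C(C)(C)OS(=O)(=O)[N-]C(=O)OC.CC[NH+](CC)CC | intermediate
28 | (3S,4S)-1-methyl-4-(prop-1-en-2-yl)-3-[(3S,7S,10E)-3,7,11,15-tetramethylhexadeca-1,10,14-trien-7-yl]cyclohex-1-ene | C=C[C@@H](C)CCC[C@@](C)(CC/C=C(\C)CCC=C(C)C)[C@H]1C=C(C)CC[C@@H]1C(=C)C | target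

## Step count and risks

Total steps: 13. Longest linear sequence: 10 steps (1, 2, 6, 7, 8, 9, 10, 11, 12, 13).

**1. Step 11 (Proposed new method).**
- What may go wrong: methyl capture at C3 instead of Cq with the cyclopropane kept, proton loss from the CH2 groups flanking Cq, or full ionisation to a free tertiary cation with loss of the facial memory at Cq.
- Fallback, from 21 back to 24: ring opening and C–C bond formation are separated into two known operations. Me3SiCl (CH2Cl2, −78 → −20 °C) should trigger the Julia-type cyclopropylcarbinyl-to-homoallyl rearrangement. Chloride enters at Cq anti to the breaking C2–Cq bond and gives the homoallylic tertiary chloride F1. The isolated chloride is then C-methylated with AlMe3 in CH2Cl2 at −78 °C, the established SN1-type methylation of tertiary alkyl chlorides. Re-ionisation is assisted by the C2=C3 π bond (homoallyl participation of the i-steroid type), so net retention relative to F1 is expected and 24 is reached. Any Cq epimer would have to be removed chromatographically at the stage of 26.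

**2. Step 6 (Proposed new method).**
- What may go wrong: sluggish SN2 attack of the neutral alkenylcopper, electron-transfer reduction of the triflate, self-lactonisation of the triflate through its distal ester, or deprotonation of the doubly activated C6–H of the product with loss of configuration.
- Fallback, from 14 back to 15: C6 is set by auxiliary-controlled enolate chemistry instead of substitution. Compound 14 is converted with 1-pentynyllithium into the mixed cuprate and opened onto ethylene oxide to give the homoallylic alcohol F2. Jones oxidation (acetone, 0 °C) gives the β,γ-unsaturated acid F3. Pivaloyl chloride/Et3N followed by lithiated (S)-4-benzyloxazolidin-2-one gives the imide F4. Its titanium enolate (TiCl3(OiPr), i-Pr2NEt, CH2Cl2) adds to methyl acrylate from the face opposite the benzyl group and gives the Michael adduct F5 with (S)-C6. MeOMgBr in MeOH then exchanges the auxiliary for methoxide and delivers 15.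

**3. Step 9.**
- What may go wrong: insufficient facial discrimination at C1=Cq, diversion of the carbene into C–H insertion or dimerisation, or thermal loss of the diazoketone before it meets the catalyst.
- Fallback, from 15 back to 20: the same α-oxo carbene is generated from an alkyne rather than a diazo compound. Half-reduction of the unhindered ester of 15 with DIBAL-H (toluene, −78 °C) gives the ester aldehyde F6. Colvin homologation with lithiated trimethylsilyldiazomethane (THF, −78 °C → rt) gives the terminal alkyne F7. Gold(I)-catalysed alkyne oxidation (bulky phosphine–gold triflimide, 8-methylquinoline N-oxide, 1,2-dichloroethane, rt) places oxygen on C3 and the carbene on C2. This ligand-shielded carbene cyclopropanates C1=Cq at room temperature to give 20.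

Further compounds
F1 | step 11 | methyl (1S,2S)-2-[(3S,7R,10E)-7-chloro-3,11,15-trimethylhexadeca-1,10,14-trien-7-yl]-4-methylcyclohex-3-ene-1-carboxylate | C=C[C@@H](C)CCC[C@@](Cl)(CC/C=C(\C)CCC=C(C)C)[C@H]1C=C(C)CC[C@@H]1C(=O)OC
F2 | step 6 | (3E,7E)-8,12-dimethyl-4-[(4S)-4-methylhex-5-en-1-yl]trideca-3,7,11-trien-1-ol | OCC/C=C(\CCC[C@H](C)C=C)CC/C=C(\C)CCC=C(C)C
F3 | step 6 | (3E,7E)-8,12-dimethyl-4-[(4S)-4-methylhex-5-en-1-yl]trideca-3,7,11-trienoic acid | OC(=O)C/C=C(\CCC[C@H](C)C=C)CC/C=C(\C)CCC=C(C)C
F4 | step 6 | (4S)-4-benzyl-3-{(3E,7E)-8,12-dimethyl-4-[(4S)-4-methylhex-5-en-1-yl]trideca-3,7,11-trienoyl}-1,3-oxazolidin-2-one | O=C(C/C=C(\CCC[C@H](C)C=C)CC/C=C(\C)CCC=C(C)C)N1[C@@H](Cc2ccccc2)COC1=O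
F5 | step 6 | methyl (4S,5E,9E)-4-{[(4S)-4-benzyl-2-oxo-1,3-oxazolidin-3-yl]carbonyl}-10,14-dimethyl-6-[(4S)-4-methylhex-5-en-1-yl]pentadeca-5,9,13-trienoate | COC(=O)CC[C@H](C(=O)N1[C@@H](Cc2ccccc2)COC1=O)/C=C(\CCC[C@H](C)C=C)CC/C=C(\C)CCC=C(C)C
F6 | step 9 | methyl (2S,3E,7E)-8,12-dimethyl-4-[(4S)-4-methylhex-5-en-1-yl]-2-(3-oxopropyl)trideca-3,7,11-trienoate | O=CCC[C@H](C(=O)OC)/C=C(\CCC[C@H](C)C=C)CC/C=C(\C)CCC=C(C)C
F7 | step 9 | methyl (2S,3E,7E)-2-(but-3-yn-1-yl)-8,12-dimethyl-4-[(4S)-4-methylhex-5-en-1-yl]trideca-3,7,11-trienoate | C#CCC[C@H](C(=O)OC)/C=C(\CCC[C@H](C)C=C)CC/C=C(\C)CCC=C(C)C
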